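A direct plan would take phlorbutyrophenone A1, convert part of it into butyrylfilicinic acid A2 by base-mediated gem-dimethylation, and join one A1 with two A2 through formaldehyde A3 in aqueous alkali. Its weakest steps would be, first, the dearomatising C-methylation, which would give mono-, di-, tri- and O-methylated products side by side because every ring carbon and oxygen of the phloroglucinol anion is nucleophilic. Second, the bridge formation, in which three competing nucleophilic rings and unselective quinone methides would give a statistical mixture with homodimers such as the bis-filicinic acid A4. Third, the alkaline medium, in which bridges already formed would exchange by retro-Michael cleavage.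

In the target each bridge carbon, the neighbouring phenolic oxygen of ring B and C2–C3 of an outer ring (rings A and C; C1 carries the butanoyl group, C3 the bridge, C5 the two methyls) map onto a dihydrocoumarin, and C4–C5–C6–C1 with the butanoyl group map onto 3,3-dimethyl-6-propylpyran-2,4-dione. The route therefore annulates ring B with two lactones and, in one flask, acylates their enolates with this enol lactone and lets each liberated β-diketone close onto its aryl lactone. Four C–C bonds and both dearomatised rings would form in one operation, the lactone oxygens would return as phenols, and neither C-methylation of a phloroglucinol nor formaldehyde bridging in alkali would be needed.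

Key step: step 4

Assumption: in step 2 each propanoic acid arm could lactonise onto either neighbouring phenol; the isomer that keeps the hydroxyl next to the butanoyl group free (hydrogen-bonded) is drawn as 5, and a regioisomeric bis-lactone would give the same target in step 4 because every lactone oxygen is released as a phenol.

Step 1
Reactants: 1 phloroglucinol; 2 butanoyl chloride
Product: 3 1-(2,4,6-trihydroxyphenyl)butan-1-one (phlorbutyrophenone)
Conditions: AlCl3 (3.5 equiv), PhNO2, 60 °C; ice/aq. HCl
Reagents that add atoms: none
Why: Friedel–Crafts C-acylation of the electron-rich triol should stop at the mono-ketone because the chelated acyl group deactivates the ring; no stereocentre is formed.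

Step 2
Reactants: 3 phlorbutyrophenone; 4 prop-2-enoic acid (acrylic acid, 3 equiv)
Product: 5 6-butanoyl-5-hydroxy-3,4,9,10-tetrahydro-2H,8H-pyrano[2,3-f]chromene-2,8-dione
Conditions: Amberlyst-15 (sulfonic acid resin), toluene, 110 °C, Dean–Stark
Reagents that add atoms: none
Why: Twofold acid-catalysed hydroarylation (Friedel–Crafts-type conjugate addition of the two free ring carbons to acrylic acid) followed by lactonisation onto a flanking phenol, the known dihydrocoumarin synthesis from phloroglucinols and acrylic acid, should end at the bis-lactone because no free ring carbon remains; no stereocentre is formed.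

Step 3
Reactants: 6 pentan-2-one (2.1 equiv); 7 2,2-dimethylpropanedioyl dichloride (dimethylmalonyl dichloride, 1.0 equiv)
Product: 8 3,3-dimethyl-6-propyl-2H-pyran-2,4(3H)-dione
Conditions: LiN(iPr)2 (2.1 equiv), THF, −78 °C; then 7, −78 → 0 °C
Reagents that add atoms: none
Why: The kinetic (methyl-side) lithium enolate is C-acylated by one acid chloride, the second enolate equivalent deprotonates the new β-diketone and its enolate oxygen closes onto the second acid chloride (pyran-2,4-dione synthesis of the Effenberger type), the gem-dimethyl carbon excluding ketene formation and aromatisation; no stereocentre is formed.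

Step 4
Reactants: 5 bis-lactone (1 equiv); 8 3,3-dimethyl-6-propyl-2H-pyran-2,4(3H)-dione (2.4 equiv)
Product: 10 1-[3,5-bis[(5-butanoyl-2,6-dihydroxy-3,3-dimethyl-4-oxocyclohexa-1,5-dien-1-yl)methyl]-2,4,6-trihydroxyphenyl]butan-1-one (target), via 3,9-diacyl bis-lactone 9 (not isolated)
Conditions: LiN(SiMe3)2 (3.1 equiv), THF, −78 °C; 8, −78 °C; LiN(SiMe3)2 (2.1 equiv), then MgBr2·OEt2 (4 equiv), −78 °C → rt; cold 1 M HCl
Reagents that add atoms: none
Why: Proposed new method: LiN(SiMe3)2 removes the phenol proton and then the two lactone α-protons of 5 (an aryl δ-lactone C–H is more acidic than the α-C–H of the twisted, doubly ortho-substituted and phenoxide-conjugated butanoyl ketone), each lactone enolate attacks the enol-lactone carbonyl C2 of 8 in a Claisen acylation, and collapse of the tetrahedral intermediate expels the ring oxygen as a β-diketone enolate to give 9, in which this enolate carbon sits six atoms from the aryl lactone carbonyl. On warming, the magnesium-chelated enolate carbon closes onto that carbonyl in a 6-exo-trig Claisen (Dieckmann-type) step, directly or through the acylketene formed by E1cB loss of the phenoxide, so that each dihydrocoumarin becomes a 2-butanoyl-4,4-dimethylcyclohexane-1,3,5-trione ring and its lactone oxygen is released as a phenol of ring B. The closest known reaction types are the opening of enol lactones by carbanions (Fujimoto–Belleau type), the Claisen-mode cyclisation of 3,5,7-triketo esters to acylphloroglucinols under magnesium chelation, and annulations that end in a Dieckmann closure with loss of a leaving group (Hauser–Kraus and Staunton–Weinreb annulations). No stereocentre is set: the target is achiral and the two enolisable centres C3 and C9 of 9 become sp2 carbons. The step needs attack at C2 of 8 and not conjugate addition at C6, which the hard lithium enolate and the fully substituted, alkyl- and oxygen-bearing C6 should secure, and it needs C- over O-acylation and Claisen- over aldol-mode closure, which magnesium chelation of the β-diketone oxygens, the reversibility of the aldol and O-acyl alternatives and the stability of the trione enolate should secure. The second portion of base takes up the acidic C–H of each acylated arm so that unreacted lactone enolate is not quenched, and the product leaves the flask as a chelated polyanion at or below rt, which should limit base-induced exchange of the new bridges.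

Compound list
1 | phloroglucinol (benzene-1,3,5-triol) | Oc1cc(O)cc(O)c1 | starting material
2 | butanoyl chloride | CCCC(Cl)=O | starting material
3 | 1-(2,4,6-trihydroxyphenyl)butan-1-one (phlorbutyrophenone) | CCCC(=O)c1c(O)cc(O)cc1O | intermediate
4 | prop-2-enoic acid (acrylic acid) | C=CC(=O)O | starting material
5 | 6-butanoyl-5-hydroxy-3,4,9,10-tetrahydro-2H,8H-pyrano[2,3-f]chromene-2,8-dione | CCCC(=O)c1c(O)c2CCC(=O)Oc2c2CCC(=O)Oc12 | intermediate
6 | pentan-2-one | CCCC(C)=O | starting material
7 | 2,2-dimethylpropanedioyl dichloride (dimethylmalonyl dichloride) | CC(C)(C(=O)Cl)C(=O)Cl | starting material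
8 | 3,3-dimethyl-6-propyl-2H-pyran-2,4(3H)-dione | CCCC1=CC(=O)C(C)(C)C(=O)O1 | intermediate
9 | 6-butanoyl-3,9-bis(2,2-dimethyl-3,5-dioxooctanoyl)-5-hydroxy-3,4,9,10-tetrahydro-2H,8H-pyrano[2,3-f]chromene-2,8-dione (C3 and C9 unassigned and enolisable; present as polyanion in the flask) | CCCC(=O)c1c(O)c2CC(C(=O)C(C)(C)C(=O)CC(=O)CCC)C(=O)Oc2c2CC(C(=O)C(C)(C)C(=O)CC(=O)CCC)C(=O)Oc12 | intermediate (not isolated)
10 | 1-[3,5-bis[(5-butanoyl-2,6-dihydroxy-3,3-dimethyl-4-oxocyclohexa-1,5-dien-1-yl)methyl]-2,4,6-trihydroxyphenyl]butan-1-one (achiral) | CCCC(=O)C1=C(O)C(Cc2c(O)c(CC3=C(O)C(C)(C)C(=O)C(C(=O)CCC)=C3O)c(O)c(C(=O)CCC)c2O)=C(O)C(C)(C)C1=O | target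

Total step count: 4. Longest linear sequence: 3 steps (1 → 3 → 5 → 10); the second branch (6 + 7 → 8) has 1 step.

Steps most likely to fail

Step 4. The twofold acylation could stay incomplete through proton transfer from acylated arms to unreacted lactone enolate, the enolate could add to C6 of 8 instead of C2, closure could occur through oxygen instead of carbon, and the finished bridges could exchange in the basic medium. The fallback would make the outer rings first and join them to ring B reductively under neutral conditions. It sets out from 3: known gem-dimethylation (NaOMe, MeI, MeOH) would give 2-butanoyl-3,5-dihydroxy-6,6-dimethylcyclohexa-2,4-dien-1-one (butyrylfilicinic acid) F1, and Vilsmeier–Haack diformylation (POCl3, DMF) of a second portion of 3 would give 5-butanoyl-2,4,6-trihydroxybenzene-1,3-dicarbaldehyde F2. Three-component Knoevenagel condensation/transfer hydrogenation of F2 with two equivalents of F1 and Hantzsch ester (L-proline cat., CH2Cl2, rt) would come back to the route at 10.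

Step 2. The reaction could stall after the first lactone, because the new acyloxy group lowers the nucleophilicity of the ring, or acrylic acid could acylate the ring and lead to chromanones. The fallback would bring in the bridge carbons as formyl groups. It sets out from 3 by way of the dialdehyde F2 described above, which would be condensed with Meldrum's acid and reduced in the same flask with Hantzsch ester (L-proline cat., EtOH, rt) to 5,5'-[(5-butanoyl-2,4,6-trihydroxy-1,3-phenylene)bis(methylene)]bis(2,2-dimethyl-1,3-dioxane-4,6-dione) F3. Heating (pyridine, toluene, 110 °C) would lactonise each unit with loss of acetone to 6-butanoyl-5-hydroxy-2,8-dioxo-3,4,9,10-tetrahydro-2H,8H-pyrano[2,3-f]chromene-3,9-dicarboxylic acid F4, which would decarboxylate under the same conditions and come back to the route at 5.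

Step 3. The enolate could be O-acylated, the diacid chloride could be acylated twice, and enolate equilibration could erode the regiochemistry. The fallback would build the chain by a crossed Claisen condensation on a non-enolisable diester. It sets out from 6: condensation with dimethyl 2,2-dimethylpropanedioate F5 (NaH, THF, reflux; acylation at the methyl group) would give methyl 2,2-dimethyl-3,5-dioxooctanoate F6. Saponification (LiOH, aq. THF, 0 °C) would give 2,2-dimethyl-3,5-dioxooctanoic acid F7, and dehydrative enol lactonisation (trifluoroacetic anhydride, CH2Cl2, 0 °C) would come back to the route at 8.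

Further compounds
F1 | step 4 | 2-butanoyl-3,5-dihydroxy-6,6-dimethylcyclohexa-2,4-dien-1-one (butyrylfilicinic acid) | CCCC(=O)C1=C(O)C=C(O)C(C)(C)C1=O
F2 | step 4 | 5-butanoyl-2,4,6-trihydroxybenzene-1,3-dicarbaldehyde | CCCC(=O)c1c(O)c(C=O)c(O)c(C=O)c1O
F3 | step 2 | 5,5'-[(5-butanoyl-2,4,6-trihydroxy-1,3-phenylene)bis(methylene)]bis(2,2-dimethyl-1,3-dioxane-4,6-dione) | CCCC(=O)c1c(O)c(CC2C(=O)OC(C)(C)OC2=O)c(O)c(CC2C(=O)OC(C)(C)OC2=O)c1O
F4 | step 2 | 6-butanoyl-5-hydroxy-2,8-dioxo-3,4,9,10-tetrahydro-2H,8H-pyrano[2,3-f]chromene-3,9-dicarboxylic acid (C3 and C9 unassigned) | CCCC(=O)c1c(O)c2CC(C(=O)O)C(=O)Oc2c2CC(C(=O)O)C(=O)Oc12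
F5 | step 3 | dimethyl 2,2-dimethylpropanedioate | COC(=O)C(C)(C)C(=O)OC
F6 | step 3 | methyl 2,2-dimethyl-3,5-dioxooctanoate | CCCC(=O)CC(=O)C(C)(C)C(=O)OC
F7 | step 3 | 2,2-dimethyl-3,5-dioxooctanoic acid | CCCC(=O)CC(=O)C(C)(C)C(=O)O
A1 | direct plan | 1-(2,4,6-trihydroxyphenyl)butan-1-one (phlorbutyrophenone) | CCCC(=O)c1c(O)cc(O)cc1O
A2 | direct plan | 2-butanoyl-3,5-dihydroxy-6,6-dimethylcyclohexa-2,4-dien-1-one (butyrylfilicinic acid) | CCCC(=O)C1=C(O)C=C(O)C(C)(C)C1=O
A3 | direct plan | formaldehyde | C=O
A4 | direct plan | methylenebis(butyrylfilicinic acid), the bis-filicinic acid homodimer | CCCC(=O)C1=C(O)C(CC2=C(O)C(C)(C)C(=O)C(C(=O)CCC)=C2O)=C(O)C(C)(C)C1=O
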